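The benzene ring of the benzo[c]thiophen-1(3H)-one is made last, from a four-membered ring. The feature exploited is the para relation of the oxygens on C4 and C7 of the carbocycle (C3a–C4–C5–C6–C7–C7a): C4–C5–C6–C7 is taken from a cyclobutenone and C7a–C3a from an alkene. The precursor is a 4-hydroxy-3-prenylcyclobutenone whose carbinol carbon carries a Z enoate with the S-trityl, O-silyl side chain. On heating it opens to a dienylketene that closes the C4–C3a bond and aromatises, giving the fully substituted hydroquinone ester in one operation. A cyclobutenedione monoketal fixes the regiochemistry beforehand; thiolactonisation and desilylation finish the synthesis.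

Key step: step 12

Remark: prenyl = 3-methylbut-2-en-1-yl, trityl = triphenylmethyl, TBS = tert-butyldimethylsilyl; the carbinol carbon of 10, 13, 16 and 17 is racemic or a mixture of both configurations, which is of no consequence because it becomes planar later.

Step 1
Reactants: 1 (E)-oct-2-en-1-ol
Product: 2 [(2R,3R)-3-pentyloxiran-2-yl]methanol
Conditions: Ti(OiPr)4 (10 mol%), D-(−)-diisopropyl tartrate (12 mol%), t-BuOOH (in decane), 4 Å MS, CH2Cl2, −20 °C
Reagents that add atoms: tert-butyl hydroperoxide CC(C)(C)OO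
Why: Sharpless asymmetric epoxidation of an E allylic alcohol is highly predictable, and with the D-(−)-tartrate ligand the titanium-bound peroxide is delivered to the alkene face that gives the (2R,3R)-epoxy alcohol, so both stereocentres are set by the reagent.

Step 2
Reactants: 2 [(2R,3R)-3-pentyloxiran-2-yl]methanol
Product: 3 (2S,3R)-3-pentyloxirane-2-carbaldehyde
Conditions: TEMPO (cat.), PhI(OAc)2, CH2Cl2, rt
Reagents that add atoms: none
Why: Oxoammonium (TEMPO) oxidation with PhI(OAc)2 as terminal oxidant stops at the aldehyde and is neither basic nor strongly acidic, so the epoxide and the α-stereocentre are preserved (the descriptor at C2 changes only through the priority rules).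

Step 3
Reactants: 3 (2S,3R)-3-pentyloxirane-2-carbaldehyde
Product: 4 (2R,3R)-2-ethynyl-3-pentyloxirane
Conditions: dimethyl (1-diazo-2-oxopropyl)phosphonate, K2CO3, MeOH, 0 °C → rt
Reagents that add atoms: dimethyl (1-diazo-2-oxopropyl)phosphonate COP(=O)(OC)C(=[N+]=[N-])C(C)=O
Why: Ohira–Bestmann (Seyferth–Gilbert) homologation converts the aldehyde into the terminal alkyne under mild carbonate conditions, and the oxiranyl α-carbon keeps its spatial arrangement because it does not enolise readily (the descriptor again changes only through the priority rules).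

Step 4
Reactants: 4 (2R,3R)-2-ethynyl-3-pentyloxirane
Product: 5 (3S,4R)-3-(tritylsulfanyl)non-1-yn-4-ol
Conditions: Ph3CSH, Et3N, MeOH/THF, rt → 40 °C
Reagents that add atoms: triphenylmethanethiol SC(c1ccccc1)(c1ccccc1)c1ccccc1
Why: Base-mediated thiolate opening of the epoxide is an SN2 process at the propargylic carbon, which is activated by the alkyne and less hindered than the pentyl-bearing carbon, so sulfur enters with inversion to give the 3S sulfide while the carbinol carbon keeps its R configuration (anti product from the trans epoxide).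

Step 5
Reactants: 5 (3S,4R)-3-(tritylsulfanyl)non-1-yn-4-ol
Product: 6 tert-butyldimethyl{[(3S,4R)-3-(tritylsulfanyl)non-1-yn-4-yl]oxy}silane
Conditions: TBSOTf, 2,6-lutidine, CH2Cl2, 0 °C
Reagents that add atoms: tert-butyldimethylsilyl triflate CC(C)(C)[Si](C)(C)OS(=O)(=O)C(F)(F)F
Why: Silylation of the hindered secondary alcohol with the silyl triflate and a hindered pyridine base is a standard protection that tolerates the thioether and the alkyne.

Step 6
Reactants: 6 tert-butyldimethyl{[(3S,4R)-3-(tritylsulfanyl)non-1-yn-4-yl]oxy}silane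
Product: 8 methyl (4S,5R)-5-(tert-butyldimethylsilyloxy)-4-(tritylsulfanyl)dec-2-ynoate, via lithium acetylide 7 (not isolated)
Conditions: n-BuLi, THF, −78 °C; ClCO2Me, −78 → 0 °C
Reagents that add atoms: methyl chloroformate COC(Cl)=O
Why: Deprotonation of the terminal alkyne, by far the most acidic C–H bond, and acylation of the lithium acetylide with methyl chloroformate is the standard ynoate synthesis, and at −78 °C the propargylic stereocentre is not touched.

Step 7
Reactants: 9 dimethyl squarate (3,4-dimethoxycyclobut-3-ene-1,2-dione)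
Product: 10 4-allyl-4-hydroxy-2,3-dimethoxycyclobut-2-en-1-one
Conditions: allylMgBr, THF, −78 °C; sat. aq NH4Cl
Reagents that add atoms: allylmagnesium bromide C=CC[Mg]Br
Why: Grignard 1,2-addition to one carbonyl of the squarate is the standard entry into squarate chemistry, and a symmetrical allyl nucleophile avoids the allylic transposition that a prenyl-metal reagent would suffer; the racemic carbinol centre disappears in step 8.

Step 8
Reactants: 10 4-allyl-4-hydroxy-2,3-dimethoxycyclobut-2-en-1-one
Product: 11 2-allyl-3,4,4-trimethoxycyclobut-2-en-1-one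
Conditions: BF3·OEt2 (cat.), MeOH, 4 Å MS, CH2Cl2, 0 °C → rt
Reagents that add atoms: methanol CO
Why: Lewis acid ionisation of the tertiary allylic alcohol gives a methoxy-stabilised cyclobutenyl cation that methanol captures at the methoxy-bearing terminus, the known route from squarate adducts to cyclobutenedione monoketals (1,3-transposition with ketalisation).

Step 9
Reactants: 11 2-allyl-3,4,4-trimethoxycyclobut-2-en-1-one
Product: 12 3,4,4-trimethoxy-2-prenylcyclobut-2-en-1-one
Conditions: 2-methylbut-2-ene (excess), second-generation Grubbs catalyst RuCl2(=CHPh)(H2IMes)(PCy3) (3 mol%), CH2Cl2, 40 °C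
Reagents that add atoms: 2-methylbut-2-ene CC=C(C)C
Why: Olefin cross-metathesis with an excess of 2-methylbut-2-ene converts the terminal allyl group into the prenyl group, the tetrasubstituted ring alkene being inert to the ruthenium carbene.

Step 10
Reactants: 12 3,4,4-trimethoxy-2-prenylcyclobut-2-en-1-one
Product: 14 4,4-dimethoxy-2-prenylcyclobut-2-en-1-one, via allylic alcohol 13 (not isolated)
Conditions: i-Bu2AlH, CH2Cl2, −78 °C; then 1 M HCl, THF, 0 °C
Reagents that add atoms: water O
Why: 1,2-Reduction of the vinylogous ester carbonyl followed by acid-induced allylic transposition with loss of methanol (Stork–Danheiser-type sequence) places the carbonyl next to the prenyl-bearing carbon and hydrogen on the other alkene carbon, while the ketal, now flanked by a carbonyl, resists hydrolysis.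

Step 11
Reactants: 8 methyl (4S,5R)-5-(tert-butyldimethylsilyloxy)-4-(tritylsulfanyl)dec-2-ynoate; 14 4,4-dimethoxy-2-prenylcyclobut-2-en-1-one
Product: 17 methyl (2Z,4S,5R)-5-(tert-butyldimethylsilyloxy)-2-(1-hydroxy-4-oxo-2-prenylcyclobut-2-en-1-yl)-4-(tritylsulfanyl)dec-2-enoate, via aluminium allenolate 15 (not isolated), via ketal adduct 16 (not isolated)
Conditions: i-Bu2AlH, HMPA, THF, 0 °C; add 8, 0 °C; add 14, −20 °C → rt; then 1 M HCl, THF, 0 °C → rt
Reagents that add atoms: water O
Why: Conjugate hydroalumination of the ynoate with i-Bu2AlH–HMPA gives an aluminium allenolate that adds through its α-carbon to the single free carbonyl of 14 (reductive aldol giving a Morita–Baylis–Hillman-type adduct), the electrophile approaching beside the β-hydrogen so that the Z enoate results, and the acidic work-up hydrolyses the allylic ketal; the carbinol carbon forms in both configurations, and the monoketal guarantees that it lies next to the prenyl-bearing ring carbon.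

Step 12
Reactants: 17 methyl (2Z,4S,5R)-5-(tert-butyldimethylsilyloxy)-2-(1-hydroxy-4-oxo-2-prenylcyclobut-2-en-1-yl)-4-(tritylsulfanyl)dec-2-enoate
Product: 20 methyl 3,6-dihydroxy-5-prenyl-2-[(1S,2R)-2-(tert-butyldimethylsilyloxy)-1-(tritylsulfanyl)heptyl]benzoate, via dienylketene 18 (not isolated), via cyclohexadienone 19 (not isolated)
Conditions: PhMe (degassed), 110 °C, Ar; aq Na2S2O4 wash
Reagents that add atoms: none
Why: Thermal conrotatory 4π opening of the cyclobutenone cleaves the bond between the carbonyl carbon and the carbinol carbon and gives dienylketene 18, in which the hydroxyl has rotated outward and the enoate inward, next to the ketene. Disrotatory 6π electrocyclisation then joins the ketene carbon to the β-carbon of the enoate (the future C4–C3a bond), closing the six-membered carbocycle as cyclohexadienone 19, and enolisation of its one sp3 ring carbon gives the aromatic hydroquinone; the closest known reaction type is the Moore rearrangement of 4-alkenyl-4-hydroxycyclobutenones. The ring is closed by electrocyclisation and not by an ionic cyclisation, so thioether, silyl ether, ester and prenyl group are spectators at 110 °C. No lasting stereocentre is created, since the ring carbon that is sp3 in 19 becomes aromatic, and the two side-chain stereocentres take no part in any bond change under these neutral conditions. The only selectivity required is the torquoselectivity of the opening, secured by the strong outward preference of the donor hydroxyl, while the Z enoate keeps the bulky side chain outward on the closing terminus and the substitution pattern is fixed by the connectivity of 17. Air is excluded and a dithionite wash is used so that the hydroquinone is not oxidised to the quinone.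

Step 13
Reactants: 20 methyl 3,6-dihydroxy-5-prenyl-2-[(1S,2R)-2-(tert-butyldimethylsilyloxy)-1-(tritylsulfanyl)heptyl]benzoate
Product: 22 (3S)-3-[(1R)-1-(tert-butyldimethylsilyloxy)hexyl]-4,7-dihydroxy-6-prenyl-benzo[c]thiophen-1(3H)-one, via thiol 21 (not isolated)
Conditions: TFA, Et3SiH, CH2Cl2, 0 °C; evaporate (PhMe azeotrope); then AlMe3, PhMe, 0 °C → rt; 1 M HCl
Reagents that add atoms: none
Why: Acidolysis of the S–trityl bond with silane capture of the trityl cation frees the thiol, and its dimethylaluminium thiolate then displaces methoxide from the ortho ester (aluminium-mediated ester-to-thioester exchange, five-membered ring closure driven by the Al–O bond), a non-oxidising, aprotic closure that spares the hydroquinone, the prenyl group and the silyl ether, which in turn keeps the C1' oxygen from competing for the acyl group.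

Step 14
Reactants: 22 (3S)-3-[(1R)-1-(tert-butyldimethylsilyloxy)hexyl]-4,7-dihydroxy-6-prenyl-benzo[c]thiophen-1(3H)-one
Product: 23 asperglaucin A, (3S)-4,7-dihydroxy-3-[(1R)-1-hydroxyhexyl]-6-prenyl-benzo[c]thiophen-1(3H)-one
Conditions: HF·pyridine, pyridine, THF, 0 °C → rt
Reagents that add atoms: none
Why: Fluoride cleavage of the secondary silyl ether with pyridine-buffered HF is mild and non-basic, so the thiolactone, the C3 stereocentre and the hydroquinone are not endangered.

Compound list
1 | (E)-oct-2-en-1-ol | CCCCC/C=C/CO | starting material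
2 | [(2R,3R)-3-pentyloxiran-2-yl]methanol | CCCCC[C@H]1O[C@@H]1CO | intermediate
3 | (2S,3R)-3-pentyloxirane-2-carbaldehyde | CCCCC[C@H]1O[C@@H]1C=O | intermediate
4 | (2R,3R)-2-ethynyl-3-pentyloxirane | CCCCC[C@H]1O[C@@H]1C#C | intermediate
5 | (3S,4R)-3-(tritylsulfanyl)non-1-yn-4-ol | CCCCC[C@@H](O)[C@@H](SC(c1ccccc1)(c1ccccc1)c1ccccc1)C#C | intermediate
6 | tert-butyldimethyl{[(3S,4R)-3-(tritylsulfanyl)non-1-yn-4-yl]oxy}silane | CCCCC[C@@H](O[Si](C)(C)C(C)(C)C)[C@@H](SC(c1ccccc1)(c1ccccc1)c1ccccc1)C#C | intermediate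
7 | lithium acetylide of 6 | CCCCC[C@@H](O[Si](C)(C)C(C)(C)C)[C@@H](SC(c1ccccc1)(c1ccccc1)c1ccccc1)C#C[Li] | intermediate
8 | methyl (4S,5R)-5-(tert-butyldimethylsilyloxy)-4-(tritylsulfanyl)dec-2-ynoate | CCCCC[C@@H](O[Si](C)(C)C(C)(C)C)[C@@H](SC(c1ccccc1)(c1ccccc1)c1ccccc1)C#CC(=O)OC | intermediate
9 | dimethyl squarate (3,4-dimethoxycyclobut-3-ene-1,2-dione) | COC1=C(OC)C(=O)C1=O | starting material
10 | 4-allyl-4-hydroxy-2,3-dimethoxycyclobut-2-en-1-one (racemic) | C=CCC1(O)C(OC)=C(OC)C1=O | intermediate
11 | 2-allyl-3,4,4-trimethoxycyclobut-2-en-1-one | C=CCC1=C(OC)C(OC)(OC)C1=O | intermediate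
12 | 3,4,4-trimethoxy-2-prenylcyclobut-2-en-1-one | CC(C)=CCC1=C(OC)C(OC)(OC)C1=O | intermediate
13 | 3,4,4-trimethoxy-2-prenylcyclobut-2-en-1-ol (racemic; aluminium alkoxide in the flask) | CC(C)=CCC1=C(OC)C(OC)(OC)C1O | intermediate
14 | 4,4-dimethoxy-2-prenylcyclobut-2-en-1-one | CC(C)=CCC1=CC(OC)(OC)C1=O | intermediate
15 | diisobutylaluminium allenolate of 8 | CCCCC[C@@H](O[Si](C)(C)C(C)(C)C)[C@@H](SC(c1ccccc1)(c1ccccc1)c1ccccc1)C=C=C(OC)O[Al](CC(C)C)CC(C)C | intermediate
16 | methyl (2Z,4S,5R)-5-(tert-butyldimethylsilyloxy)-2-(1-hydroxy-4,4-dimethoxy-2-prenylcyclobut-2-en-1-yl)-4-(tritylsulfanyl)dec-2-enoate (both carbinol epimers) | CCCCC[C@@H](O[Si](C)(C)C(C)(C)C)[C@@H](SC(c1ccccc1)(c1ccccc1)c1ccccc1)/C=C(/C1(O)C(CC=C(C)C)=CC1(OC)OC)C(=O)OC | intermediate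
17 | methyl (2Z,4S,5R)-5-(tert-butyldimethylsilyloxy)-2-(1-hydroxy-4-oxo-2-prenylcyclobut-2-en-1-yl)-4-(tritylsulfanyl)dec-2-enoate (both carbinol epimers) | CCCCC[C@@H](O[Si](C)(C)C(C)(C)C)[C@@H](SC(c1ccccc1)(c1ccccc1)c1ccccc1)/C=C(/C1(O)C(CC=C(C)C)=CC1=O)C(=O)OC | intermediate
18 | dienylketene: methyl (2Z,4S,5R)-5-(tert-butyldimethylsilyloxy)-2-[(1E)-1-hydroxy-4-oxo-2-prenylbuta-1,3-dien-1-yl]-4-(tritylsulfanyl)dec-2-enoate | CCCCC[C@@H](O[Si](C)(C)C(C)(C)C)[C@@H](SC(c1ccccc1)(c1ccccc1)c1ccccc1)/C=C(C(=O)OC)/C(O)=C(CC=C(C)C)\C=C=O | intermediate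
19 | cyclohexadienone: methyl 2-hydroxy-5-oxo-3-prenyl-6-[(1S,2R)-2-(tert-butyldimethylsilyloxy)-1-(tritylsulfanyl)heptyl]cyclohexa-1,3-diene-1-carboxylate | CCCCC[C@@H](O[Si](C)(C)C(C)(C)C)[C@@H](SC(c1ccccc1)(c1ccccc1)c1ccccc1)C1C(=O)C=C(CC=C(C)C)C(O)=C1C(=O)OC | intermediate
20 | methyl 3,6-dihydroxy-5-prenyl-2-[(1S,2R)-2-(tert-butyldimethylsilyloxy)-1-(tritylsulfanyl)heptyl]benzoate | CCCCC[C@@H](O[Si](C)(C)C(C)(C)C)[C@@H](SC(c1ccccc1)(c1ccccc1)c1ccccc1)c1c(O)cc(CC=C(C)C)c(O)c1C(=O)OC | intermediate
21 | methyl 3,6-dihydroxy-5-prenyl-2-[(1S,2R)-2-(tert-butyldimethylsilyloxy)-1-sulfanylheptyl]benzoate | CCCCC[C@@H](O[Si](C)(C)C(C)(C)C)[C@@H](S)c1c(O)cc(CC=C(C)C)c(O)c1C(=O)OC | intermediate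
22 | (3S)-3-[(1R)-1-(tert-butyldimethylsilyloxy)hexyl]-4,7-dihydroxy-6-prenyl-benzo[c]thiophen-1(3H)-one | CCCCC[C@@H](O[Si](C)(C)C(C)(C)C)[C@H]1SC(=O)c2c(O)c(CC=C(C)C)cc(O)c21 | intermediate
23 | asperglaucin A | CCCCC[C@@H](O)[C@H]1SC(=O)c2c(O)c(CC=C(C)C)cc(O)c21 | target

Total step count: 14. Longest linear sequence: 10 steps (steps 1–6 and 11–14); the cyclobutenone branch (steps 7–10) has four steps.

Steps most likely to fail

1. Step 12. The ring-opened hydroxy ketene may be consumed by its own hydroxyl (closure to a butenolide after incomplete outward rotation), or the free hydroquinone may be oxidised during isolation. The fallback sets out from 17 and returns at 20. The carbinol is silylated (TMSOTf, Et3N, CH2Cl2, −78 °C) to the trimethylsilyl ether of 17 F1. Thermolysis of F1 (PhMe, 110 °C) proceeds through a siloxy ketene that cannot lactonise and gives the mono-silylated hydroquinone, methyl 3-hydroxy-5-prenyl-6-(trimethylsilyloxy)-2-[(1S,2R)-2-(tert-butyldimethylsilyloxy)-1-(tritylsulfanyl)heptyl]benzoate F2, which cannot be oxidised to a quinone. Citric acid in MeOH removes the trimethylsilyl group and gives 20.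

2. Step 11. The hindered aluminium allenolate may react too slowly with the congested carbonyl of 14, may add in a conjugate sense at the unsubstituted ring carbon, or residual hydride may reduce 14. The fallback sets out from 6 (through its lithium acetylide 7) and 14 and returns at 16. Acetylide 7 is added to 14 (THF, −78 °C), a well-established addition to cyclobutenones, to give the propargylic alcohol 1-[(3S,4R)-4-(tert-butyldimethylsilyloxy)-3-(tritylsulfanyl)non-1-yn-1-yl]-4,4-dimethoxy-2-prenylcyclobut-2-en-1-ol F3. Hydroxyl-directed trans-hydrostannation (Bu3SnH, [Cp*RuCl]4 cat., CH2Cl2) places tin on the carbinol-bound alkyne carbon and hydrogen trans to it, giving the (Z)-alkenylstannane F4. Hydroxyl-assisted methoxycarbonylation (Pd(OAc)2 cat., Ph3As, 1,4-benzoquinone, CO, MeOH) exchanges tin for the ester with retention and gives 16, which is hydrolysed to 17 as in the second stage of step 11.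

3. Step 13. Acyl transfer from the doubly ortho-substituted, chelated methyl ester to sulfur may stall, or the acidic stage may trigger cyclisation of the prenyl group onto the neighbouring phenol or loss of the silyl ether. The fallback sets out from 20 and returns at 22. The ester is demethylated by SN2 attack of iodide at the methyl group (LiI, EtOAc, reflux), which does not depend on access to the hindered carbonyl, to give 3,6-dihydroxy-5-prenyl-2-[(1S,2R)-2-(tert-butyldimethylsilyloxy)-1-(tritylsulfanyl)heptyl]benzoic acid F5. Brief detritylation (TFA, Et3SiH, CH2Cl2, 0 °C) gives the mercapto acid F6. Carbodiimide activation (EDC·HCl, CH2Cl2, 0 °C) closes the thiolactone to 22.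

Further compounds
F1 | step 12 | methyl (2Z,4S,5R)-5-(tert-butyldimethylsilyloxy)-2-[4-oxo-2-prenyl-1-(trimethylsilyloxy)cyclobut-2-en-1-yl]-4-(tritylsulfanyl)dec-2-enoate | CCCCC[C@@H](O[Si](C)(C)C(C)(C)C)[C@@H](SC(c1ccccc1)(c1ccccc1)c1ccccc1)/C=C(/C1(O[Si](C)(C)C)C(CC=C(C)C)=CC1=O)C(=O)OC
F2 | step 12 | methyl 3-hydroxy-5-prenyl-6-(trimethylsilyloxy)-2-[(1S,2R)-2-(tert-butyldimethylsilyloxy)-1-(tritylsulfanyl)heptyl]benzoate | CCCCC[C@@H](O[Si](C)(C)C(C)(C)C)[C@@H](SC(c1ccccc1)(c1ccccc1)c1ccccc1)c1c(O)cc(CC=C(C)C)c(O[Si](C)(C)C)c1C(=O)OC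
F3 | step 11 | 1-[(3S,4R)-4-(tert-butyldimethylsilyloxy)-3-(tritylsulfanyl)non-1-yn-1-yl]-4,4-dimethoxy-2-prenylcyclobut-2-en-1-ol | CCCCC[C@@H](O[Si](C)(C)C(C)(C)C)[C@@H](SC(c1ccccc1)(c1ccccc1)c1ccccc1)C#CC1(O)C(CC=C(C)C)=CC1(OC)OC
F4 | step 11 | 1-[(1Z,3S,4R)-4-(tert-butyldimethylsilyloxy)-1-(tributylstannyl)-3-(tritylsulfanyl)non-1-en-1-yl]-4,4-dimethoxy-2-prenylcyclobut-2-en-1-ol | CCCCC[C@@H](O[Si](C)(C)C(C)(C)C)[C@@H](SC(c1ccccc1)(c1ccccc1)c1ccccc1)/C=C(/C1(O)C(CC=C(C)C)=CC1(OC)OC)[Sn](CCCC)(CCCC)CCCC
F5 | step 13 | 3,6-dihydroxy-5-prenyl-2-[(1S,2R)-2-(tert-butyldimethylsilyloxy)-1-(tritylsulfanyl)heptyl]benzoic acid | CCCCC[C@@H](O[Si](C)(C)C(C)(C)C)[C@@H](SC(c1ccccc1)(c1ccccc1)c1ccccc1)c1c(O)cc(CC=C(C)C)c(O)c1C(=O)O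
F6 | step 13 | 3,6-dihydroxy-5-prenyl-2-[(1S,2R)-2-(tert-butyldimethylsilyloxy)-1-sulfanylheptyl]benzoic acid | CCCCC[C@@H](O[Si](C)(C)C(C)(C)C)[C@@H](S)c1c(O)cc(CC=C(C)C)c(O)c1C(=O)O
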